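## Retrosynthetic overview

1. Carotenoid numbering is used; ring A is the trimethylcyclohexene of the myristate end (C1–C6) and ring B that of the palmitate end (C1'–C6'). The polyene is cut at C11=C12 and C11'=C12' (two Wittig olefinations) into the ring A phosphonium salt 11, the commercial C10 dialdehyde 20 and the ring B phosphonium salt 19. Each ester is installed on its own fragment, so the two hydroxyls never compete.
2. Enabling feature: in ring A the carbinol carbon C3 lies between two methylenes (C2, C4), which are bonded to C1 (gem-dimethyl) and C5 (methyl-bearing), the two carbons α to C6. With C6 as a ketone, ring A is 2-methylpentan-3-one (4) bridged across both α-carbons by a C2–C3(O)–C4 unit whose middle carbon is the only lasting stereocentre.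
3. Key disconnection: a one-pot [3+3] bis-alkylation of 4 with (S)-1-chloro-3-iodo-2-silyloxypropane 3 (from (R)-epichlorohydrin) forms C4–C5 and C1–C2, closes ring A, builds the quaternary C1 and brings C3 in from the chiral pool. The C6 ketone then accepts the enynol 7 and leaves as water when C5=C6 is formed.
4. Ring B is not constructed: it comes from (R)-α-ionone 12 (C6'). C3' is oxidised, set R by CBS reduction and acylated, and the side chain is extended by two carbons to 19.
5. Order of ring formation: ring A in step 3 (the only ring closure); ring B is present from the start. Union: 11 + 20 → 21 (step 15), then 19 + 21 → 22 (step 16).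

Key step: step 3

Assumption: (R)-α-ionone is taken as purchasable in enantiopure form (fermentation-derived flavour grade), so C6' comes from the starting material; centres that are erased later (C5/C6 in 5, 6, 8, 9; C9' in 17, 18) are carried as epimer mixtures and left open in the SMILES.

## Route

Step 1
Reactants: 1 (R)-epichlorohydrin
Product: 2 (2S)-1-chloro-3-iodopropan-2-ol
Conditions: LiI (1.2 equiv), AcOH (1.5 equiv), THF, 0 → 25 °C
Reagents that add atoms: lithium iodide, [Li+].[I-]
Why: Acid-assisted halohydrin formation (iodide opens the epoxide at its unsubstituted carbon) should leave the stereocentre untouched; the descriptor changes from R to S only because CH2I now outranks CH2Cl.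

Step 2
Reactants: 2 (2S)-1-chloro-3-iodopropan-2-ol
Product: 3 tert-butyl{[(2S)-1-chloro-3-iodopropan-2-yl]oxy}dimethylsilane
Conditions: t-BuMe2SiOTf, 2,6-lutidine, CH2Cl2, −78 → 0 °C
Reagents that add atoms: tert-butyldimethylsilyl trifluoromethanesulfonate, CC(C)(C)[Si](C)(C)OS(=O)(=O)C(F)(F)F
Why: Fast O-silylation with a non-nucleophilic base should outrun epoxide re-closure and give an ether that survives the enolates, acetylide and hydride ahead.

Step 3
Reactants: 4 2-methylpentan-3-one; 3 tert-butyl{[(2S)-1-chloro-3-iodopropan-2-yl]oxy}dimethylsilane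
Product: 6 (4R)-4-[(tert-butyldimethylsilyl)oxy]-2,2,6-trimethylcyclohexan-1-one (C6 epimers), via chloro ketone 5 (not isolated)
Conditions: LiN(i-Pr)2 (1.25 equiv), 4 (1.2 equiv), THF, −78 °C; 3 (1.0 equiv), DMPU, −78 → 0 °C; then KOt-Bu (1.5 equiv), t-BuOH, 0 → 45 °C
Reagents that add atoms: none
Why: Proposed new method: kinetic deprotonation of 4 by LiN(i-Pr)2 should give the ethyl-side lithium enolate, whose carbon displaces the iodide of 3 (SN2, iodide far ahead of chloride) to form C4–C5 and give 5; KOt-Bu in t-BuOH then equilibrates the enolates of 5, and the isopropyl-side enolate, the only one that can reach a six-membered transition state through carbon, displaces chloride to form C1–C2 and the quaternary C1. The closest known reaction types are the α-alkylation of ketone lithium enolates by primary iodides, the ring closure of δ-halo ketone enolates to cyclohexanones, and [3+3] α,α'-annulations of ketone enolate equivalents with 1,3-dihalides such as 3-chloro-2-(chloromethyl)prop-1-ene; what is new is their union in one pot on an unactivated ketone and an unsymmetrical, 2-oxygenated dihalide. Ring A closes in the 6-(enolendo)-exo-tet mode. The new stereocentre at C5 should form as an epimer mixture (cis, diequatorial epimer favoured under the equilibrating base) and is erased in step 6, while C3 is not touched: its R sense in the ring is fixed only by which terminus of 3 meets which α-carbon. The step therefore needs regioselective first enolisation (CH2 over CH, secured by the kinetic base), chemoselective first displacement (I over Cl) and C- over O-alkylation in the closure (favoured by the hydrogen-bonding alcohol medium); a small excess of the first enolate consumes all of 3 before the equilibrating base is added, so that no isopropyl-side enolate of 4 can meet the iodide.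

Step 4
Reactants: 6 (4R)-4-[(tert-butyldimethylsilyl)oxy]-2,2,6-trimethylcyclohexan-1-one; 7 (2E)-3-methylpent-2-en-4-yn-1-ol
Product: 8 (4R)-4-[(tert-butyldimethylsilyl)oxy]-1-[(3E)-5-hydroxy-3-methylpent-3-en-1-yn-1-yl]-2,2,6-trimethylcyclohexan-1-ol (C1 and C6 epimers)
Conditions: 7 (1.6 equiv), n-BuLi (3.2 equiv), THF, −78 → −20 °C; then 6, −78 → 25 °C
Reagents that add atoms: none
Why: 1,2-Addition of the lithium acetylide (alkoxide–acetylide dianion of 7) to the hindered ketone has close precedent on 4-oxygenated 2,2,6-trimethylcyclohexanones; the new carbinol centre at C6 and the C5 centre are of no consequence, since both are erased in step 6.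

Step 5
Reactants: 8 (4R)-4-[(tert-butyldimethylsilyl)oxy]-1-[(3E)-5-hydroxy-3-methylpent-3-en-1-yn-1-yl]-2,2,6-trimethylcyclohexan-1-ol
Product: 9 (4R)-4-[(tert-butyldimethylsilyl)oxy]-1-[(1E,3E)-5-hydroxy-3-methylpenta-1,3-dien-1-yl]-2,2,6-trimethylcyclohexan-1-ol (C1 and C6 epimers)
Conditions: NaAlH2(OCH2CH2OMe)2 (3.5 equiv), THF, 0 → 25 °C
Reagents that add atoms: none
Why: Alkoxide-directed trans-hydroalumination of the propargylic alcohol should give the 7E alkene only and leave the 9E alkene and the silyl ether untouched.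

Step 6
Reactants: 9 (4R)-4-[(tert-butyldimethylsilyl)oxy]-1-[(1E,3E)-5-hydroxy-3-methylpenta-1,3-dien-1-yl]-2,2,6-trimethylcyclohexan-1-ol
Product: 10 {(2E,4E)-5-[(4R)-4-hydroxy-2,6,6-trimethylcyclohex-1-en-1-yl]-3-methylpenta-2,4-dien-1-yl}triphenylphosphonium bromide
Conditions: PPh3·HBr (1.3 equiv), MeOH, 0 → 25 °C; crystallisation
Reagents that add atoms: triphenylphosphine hydrobromide, [Br-].[PH+](c1ccccc1)(c1ccccc1)c1ccccc1
Why: Acid ionisation of the tertiary allylic C6 alcohol, loss of H5 to the tetrasubstituted C5=C6 alkene (which erases the C5 and C6 centres) and SN1-type capture of the extended allyl cation by PPh3 at the primary terminus C11 is an established way to polyenyl phosphonium salts; the residual acid in methanol should also remove the silyl ether, and the all-E salt is expected to crystallise.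

Step 7
Reactants: 10 {(2E,4E)-5-[(4R)-4-hydroxy-2,6,6-trimethylcyclohex-1-en-1-yl]-3-methylpenta-2,4-dien-1-yl}triphenylphosphonium bromide
Product: 11 {(2E,4E)-3-methyl-5-[(4R)-2,6,6-trimethyl-4-(tetradecanoyloxy)cyclohex-1-en-1-yl]penta-2,4-dien-1-yl}triphenylphosphonium bromide
Conditions: n-C13H27COCl (1.2 equiv), pyridine, CH2Cl2, 0 → 25 °C
Reagents that add atoms: tetradecanoyl chloride, CCCCCCCCCCCCCC(=O)Cl
Why: O-Acylation of the only hydroxyl by the acid chloride; the phosphonium centre is inert to acyl chloride and pyridine.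

Step 8
Reactants: 12 (R)-α-ionone
Product: 13 2-methyl-2-{(E)-2-[(1R)-2,6,6-trimethylcyclohex-2-en-1-yl]ethenyl}-1,3-dioxolane
Conditions: Me3SiOCH2CH2OSiMe3, Me3SiOTf (cat.), CH2Cl2, −78 °C
Reagents that add atoms: 1,2-bis(trimethylsilyloxy)ethane, C[Si](C)(C)OCCO[Si](C)(C)C
Why: Silyl-triflate-catalysed dioxolanation at low temperature should protect the side-chain carbonyl without moving the C7'=C8' double bond or touching C6'.

Step 9
Reactants: 13 2-methyl-2-{(E)-2-[(1R)-2,6,6-trimethylcyclohex-2-en-1-yl]ethenyl}-1,3-dioxolane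
Product: 14 (4R)-3,5,5-trimethyl-4-[(E)-2-(2-methyl-1,3-dioxolan-2-yl)ethenyl]cyclohex-2-en-1-one
Conditions: t-BuOOH (70% aq.), NaOCl (aq.), K2CO3, MeCN, 0 °C
Reagents that add atoms: tert-butyl hydroperoxide, CC(C)(C)OO
Why: Radical allylic oxidation (peroxyl radical, allylic peroxide, loss of tert-butanol) should take place at the ring methylene C3', the only unhindered secondary allylic position, while the basic medium preserves the dioxolane and the neopentylic C6'–H is shielded.

Step 10
Reactants: 14 (4R)-3,5,5-trimethyl-4-[(E)-2-(2-methyl-1,3-dioxolan-2-yl)ethenyl]cyclohex-2-en-1-one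
Product: 15 (1R,4R)-3,5,5-trimethyl-4-[(E)-2-(2-methyl-1,3-dioxolan-2-yl)ethenyl]cyclohex-2-en-1-ol
Conditions: (S)-2-methyl-CBS-oxazaborolidine (0.2 equiv), catecholborane (1.5 equiv), toluene, −78 °C
Reagents that add atoms: none
Why: CBS reduction, in which the (S)-catalyst treats the alkene arm of the enone as the large group, should set C3' as R (1R in 15), trans to the side chain at C6'; any cis epimer is a diastereomer and is removed by chromatography.

Step 11
Reactants: 15 (1R,4R)-3,5,5-trimethyl-4-[(E)-2-(2-methyl-1,3-dioxolan-2-yl)ethenyl]cyclohex-2-en-1-ol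
Product: 16 (3E)-4-[(1R,4R)-4-hydroxy-2,6,6-trimethylcyclohex-2-en-1-yl]but-3-en-2-one
Conditions: pyridinium p-toluenesulfonate (cat.), acetone–H2O, 25 °C
Reagents that add atoms: water, O
Why: Mild acetal hydrolysis should return the conjugated methyl ketone without ionising the secondary allylic alcohol.

Step 12
Reactants: 16 (3E)-4-[(1R,4R)-4-hydroxy-2,6,6-trimethylcyclohex-2-en-1-yl]but-3-en-2-one
Product: 17 (1R,4R)-4-[(1E)-3-hydroxy-3-methylpenta-1,4-dien-1-yl]-3,5,5-trimethylcyclohex-2-en-1-ol (C9' epimers)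
Conditions: CH2=CHMgBr (3.5 equiv), THF, −30 → 0 °C
Reagents that add atoms: vinylmagnesium bromide, C=C[Mg]Br
Why: Grignard 1,2-addition to the methyl ketone after deprotonation of the hydroxyl; the new tertiary carbinol centre forms as both epimers and is erased in step 14.

Step 13
Reactants: 17 (1R,4R)-4-[(1E)-3-hydroxy-3-methylpenta-1,4-dien-1-yl]-3,5,5-trimethylcyclohex-2-en-1-ol
Product: 18 (1R,4R)-4-[(1E)-3-hydroxy-3-methylpenta-1,4-dien-1-yl]-3,5,5-trimethylcyclohex-2-en-1-yl hexadecanoate (C9' epimers)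
Conditions: n-C15H31COCl (1.1 equiv), pyridine, CH2Cl2, 0 °C
Reagents that add atoms: hexadecanoyl chloride, CCCCCCCCCCCCCCCC(=O)Cl
Why: Acylation by the acid chloride should be selective for the secondary over the tertiary alcohol on steric grounds.

Step 14
Reactants: 18 (1R,4R)-4-[(1E)-3-hydroxy-3-methylpenta-1,4-dien-1-yl]-3,5,5-trimethylcyclohex-2-en-1-yl hexadecanoate
Product: 19 {(2E,4E)-5-[(1R,4R)-4-(hexadecanoyloxy)-2,6,6-trimethylcyclohex-2-en-1-yl]-3-methylpenta-2,4-dien-1-yl}triphenylphosphonium bromide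
Conditions: PPh3·HBr (1.05 equiv), CH2Cl2, 0 → 25 °C; crystallisation
Reagents that add atoms: triphenylphosphine hydrobromide, [Br-].[PH+](c1ccccc1)(c1ccccc1)c1ccccc1
Why: The tertiary, doubly allylic C9' carbinol should ionise far more readily than the secondary allylic ester, and PPh3 captures the cation at the primary terminus C11' (allylic transposition) to give the 9'E salt after crystallisation, with C3' and C6' not involved.

Step 15
Reactants: 11 {(2E,4E)-3-methyl-5-[(4R)-2,6,6-trimethyl-4-(tetradecanoyloxy)cyclohex-1-en-1-yl]penta-2,4-dien-1-yl}triphenylphosphonium bromide; 20 (2E,4E,6E)-2,7-dimethylocta-2,4,6-trienedial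
Product: 21 (3R)-3-(tetradecanoyloxy)-12'-apo-β-caroten-12'-al (all-E)
Conditions: 11, NaN(SiMe3)2 (1.0 equiv), THF, −78 °C; cannulated into 20 (3 equiv), THF, −78 → 0 °C; then I2 (cat.), CH2Cl2, 25 °C
Reagents that add atoms: none
Why: Wittig olefination of one formyl group of the excess dialdehyde forms C11=C12; the aprotic amide base should leave the ester alone, and catalytic iodine should equilibrate any 11Z isomer to the all-E aldehyde.

Step 16
Reactants: 19 {(2E,4E)-5-[(1R,4R)-4-(hexadecanoyloxy)-2,6,6-trimethylcyclohex-2-en-1-yl]-3-methylpenta-2,4-dien-1-yl}triphenylphosphonium bromide; 21 (3R)-3-(tetradecanoyloxy)-12'-apo-β-caroten-12'-al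
Product: 22 (3R,3'R,6'R)-β,ε-carotene-3,3'-diol 3-tetradecanoate 3'-hexadecanoate (CNP0230054.1)
Conditions: 19, NaN(SiMe3)2 (1.0 equiv), THF, −78 °C; then 21, −78 → 25 °C; then heptane, 90 °C; crystallisation
Reagents that add atoms: none
Why: The second Wittig olefination forms C11'=C12'; low-temperature ylide formation should spare both esters and the C6' centre, and thermal equilibration followed by crystallisation should give the all-E compound.

## Compound list

1 | (R)-epichlorohydrin, (2R)-2-(chloromethyl)oxirane | ClC[C@H]1CO1 | starting material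
2 | (2S)-1-chloro-3-iodopropan-2-ol | ClC[C@H](O)CI | intermediate
3 | tert-butyl{[(2S)-1-chloro-3-iodopropan-2-yl]oxy}dimethylsilane | ClC[C@H](O[Si](C)(C)C(C)(C)C)CI | intermediate
4 | 2-methylpentan-3-one | CCC(=O)C(C)C | starting material
5 | (6R)-6-[(tert-butyldimethylsilyl)oxy]-7-chloro-2,4-dimethylheptan-3-one (C4 epimers) | CC(C)C(=O)C(C)C[C@@H](O[Si](C)(C)C(C)(C)C)CCl | intermediate
6 | (4R)-4-[(tert-butyldimethylsilyl)oxy]-2,2,6-trimethylcyclohexan-1-one (C6 epimers) | O=C1C(C)C[C@@H](O[Si](C)(C)C(C)(C)C)CC1(C)C | intermediate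
7 | (2E)-3-methylpent-2-en-4-yn-1-ol | C#C/C(C)=C/CO | starting material
8 | (4R)-4-[(tert-butyldimethylsilyl)oxy]-1-[(3E)-5-hydroxy-3-methylpent-3-en-1-yn-1-yl]-2,2,6-trimethylcyclohexan-1-ol (C1 and C6 epimers) | OC/C=C(C)/C#CC1(O)C(C)C[C@@H](O[Si](C)(C)C(C)(C)C)CC1(C)C | intermediate
9 | (4R)-4-[(tert-butyldimethylsilyl)oxy]-1-[(1E,3E)-5-hydroxy-3-methylpenta-1,3-dien-1-yl]-2,2,6-trimethylcyclohexan-1-ol (C1 and C6 epimers) | OC/C=C(C)/C=C/C1(O)C(C)C[C@@H](O[Si](C)(C)C(C)(C)C)CC1(C)C | intermediate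
10 | {(2E,4E)-5-[(4R)-4-hydroxy-2,6,6-trimethylcyclohex-1-en-1-yl]-3-methylpenta-2,4-dien-1-yl}triphenylphosphonium bromide | [Br-].O[C@@H]1CC(C)=C(/C=C/C(C)=C/C[P+](c2ccccc2)(c2ccccc2)c2ccccc2)C(C)(C)C1 | intermediate
11 | {(2E,4E)-3-methyl-5-[(4R)-2,6,6-trimethyl-4-(tetradecanoyloxy)cyclohex-1-en-1-yl]penta-2,4-dien-1-yl}triphenylphosphonium bromide | [Br-].CCCCCCCCCCCCCC(=O)O[C@@H]1CC(C)=C(/C=C/C(C)=C/C[P+](c2ccccc2)(c2ccccc2)c2ccccc2)C(C)(C)C1 | intermediate
12 | (R)-α-ionone, (3E)-4-[(1R)-2,6,6-trimethylcyclohex-2-en-1-yl]but-3-en-2-one | CC(=O)/C=C/[C@H]1C(C)=CCCC1(C)C | starting material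
13 | 2-methyl-2-{(E)-2-[(1R)-2,6,6-trimethylcyclohex-2-en-1-yl]ethenyl}-1,3-dioxolane | CC1(/C=C/[C@H]2C(C)=CCCC2(C)C)OCCO1 | intermediate
14 | (4R)-3,5,5-trimethyl-4-[(E)-2-(2-methyl-1,3-dioxolan-2-yl)ethenyl]cyclohex-2-en-1-one | CC1(/C=C/[C@H]2C(C)=CC(=O)CC2(C)C)OCCO1 | intermediate
15 | (1R,4R)-3,5,5-trimethyl-4-[(E)-2-(2-methyl-1,3-dioxolan-2-yl)ethenyl]cyclohex-2-en-1-ol | O[C@H]1C=C(C)[C@H](/C=C/C2(C)OCCO2)C(C)(C)C1 | intermediate
16 | (3E)-4-[(1R,4R)-4-hydroxy-2,6,6-trimethylcyclohex-2-en-1-yl]but-3-en-2-one | O[C@H]1C=C(C)[C@H](/C=C/C(C)=O)C(C)(C)C1 | intermediate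
17 | (1R,4R)-4-[(1E)-3-hydroxy-3-methylpenta-1,4-dien-1-yl]-3,5,5-trimethylcyclohex-2-en-1-ol (C9' epimers) | O[C@H]1C=C(C)[C@H](/C=C/C(C)(O)C=C)C(C)(C)C1 | intermediate
18 | (1R,4R)-4-[(1E)-3-hydroxy-3-methylpenta-1,4-dien-1-yl]-3,5,5-trimethylcyclohex-2-en-1-yl hexadecanoate (C9' epimers) | CCCCCCCCCCCCCCCC(=O)O[C@H]1C=C(C)[C@H](/C=C/C(C)(O)C=C)C(C)(C)C1 | intermediate
19 | {(2E,4E)-5-[(1R,4R)-4-(hexadecanoyloxy)-2,6,6-trimethylcyclohex-2-en-1-yl]-3-methylpenta-2,4-dien-1-yl}triphenylphosphonium bromide | [Br-].CCCCCCCCCCCCCCCC(=O)O[C@H]1C=C(C)[C@H](/C=C/C(C)=C/C[P+](c2ccccc2)(c2ccccc2)c2ccccc2)C(C)(C)C1 | intermediate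
20 | (2E,4E,6E)-2,7-dimethylocta-2,4,6-trienedial | O=C/C(C)=C/C=C/C=C(C)/C=O | starting material
21 | (3R)-3-(tetradecanoyloxy)-12'-apo-β-caroten-12'-al (all-E) | O=C/C(C)=C/C=C/C=C(C)/C=C/C=C(C)/C=C/C1=C(C)C[C@@H](OC(=O)CCCCCCCCCCCCC)CC1(C)C | intermediate
22 | (3R,3'R,6'R)-β,ε-carotene-3,3'-diol 3-tetradecanoate 3'-hexadecanoate (lutein 3-myristate 3'-palmitate) | CCCCCCCCCCCCCCCC(=O)O[C@H]1C=C(C)[C@H](/C=C/C(C)=C/C=C/C(C)=C/C=C/C=C(C)/C=C/C=C(C)/C=C/C2=C(C)C[C@@H](OC(=O)CCCCCCCCCCCCC)CC2(C)C)C(C)(C)C1 | target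

## Step count and risks

Total step count: 16. Longest linear sequence: 9 steps (steps 1–7, 15, 16).

Steps most likely to fail:

1. Step 3 (bears the label "Proposed new method"). Proton transfer between the first enolate and 5 before 3 is consumed would scramble which α-carbon meets which terminus, costing yield and enantiopurity. O-alkylation or dehydrochlorination could also compete with the ring closure. The fallback uses known chemistry, sets out from 3 and comes back to the route at 6. Commercial methyl 4-methyl-3-oxopentanoate is C-methylated (MeI, K2CO3, acetone) to methyl 2,4-dimethyl-3-oxopentanoate F1. Its sodium enolate (NaH, DMF) is alkylated by the iodide terminus of 3 to give methyl 2-{(2R)-2-[(tert-butyldimethylsilyl)oxy]-3-chloropropyl}-2,4-dimethyl-3-oxopentanoate F2; the ester fixes the site of the first bond and leaves the isopropyl CH as the only enolisable position. LiN(i-Pr)2 in THF then closes ring A by intramolecular C-alkylation to methyl (5S)-5-[(tert-butyldimethylsilyl)oxy]-1,3,3-trimethyl-2-oxocyclohexane-1-carboxylate F3, and Krapcho dealkoxycarbonylation (LiCl, wet DMSO, 150 °C) removes the activating group to give 6.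

2. Step 10. Facial selectivity may be poor if catalyst control is opposed by the C6' centre, or if the CH2–CMe2 arm is too large to act as the small group. The fallback sets out from 14 and comes back at 15. The ketone is reduced with the catalyst of opposite sense ((R)-2-methyl-CBS-oxazaborolidine, catecholborane), for which the pairing with C6' would then be the matched one, to give the 3',6'-cis alcohol (1S,4R)-3,5,5-trimethyl-4-[(E)-2-(2-methyl-1,3-dioxolan-2-yl)ethenyl]cyclohex-2-en-1-ol F4. Mitsunobu inversion (4-nitrobenzoic acid, PPh3, diisopropyl azodicarboxylate) gives (1R,4R)-3,5,5-trimethyl-4-[(E)-2-(2-methyl-1,3-dioxolan-2-yl)ethenyl]cyclohex-2-en-1-yl 4-nitrobenzoate F5, and methanolysis (K2CO3, MeOH) gives 15.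

3. Step 14. Acid-promoted ionisation of the ring B allylic ester (loss of palmitate, epimerisation at C3', dehydration) may compete with ionisation of the tertiary carbinol. The fallback reverses the polarity of the last union; it sets out from 16 and 21 and comes back at 22.
   - Horner–Wadsworth–Emmons reaction of 16 with diethyl (cyanomethyl)phosphonate (NaH, THF) gives (2E,4E)-5-[(1R,4R)-4-hydroxy-2,6,6-trimethylcyclohex-2-en-1-yl]-3-methylpenta-2,4-dienenitrile F6.
   - i-Bu2AlH (CH2Cl2, −78 °C) gives (2E,4E)-5-[(1R,4R)-4-hydroxy-2,6,6-trimethylcyclohex-2-en-1-yl]-3-methylpenta-2,4-dienal F7.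
   - Hexadecanoyl chloride and pyridine give (1R,4R)-3,5,5-trimethyl-4-[(1E,3E)-3-methyl-5-oxopenta-1,3-dien-1-yl]cyclohex-2-en-1-yl hexadecanoate F8, which never meets acid.
   - On the other side, NaBH4 (THF–EtOH, 0 °C) reduces 21 to (3R)-3-(tetradecanoyloxy)-12'-apo-β-caroten-12'-ol F9.
   - PPh3·HBr (CH2Cl2) converts it into [(3R)-3-(tetradecanoyloxy)-12'-apo-β-caroten-12'-yl]triphenylphosphonium bromide F10.
   - Wittig olefination of F10 (NaN(SiMe3)2, THF, −78 °C) with F8, followed by thermal equilibration, gives 22.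

Further compounds
F1 | step 3 | methyl 2,4-dimethyl-3-oxopentanoate | COC(=O)C(C)C(=O)C(C)C
F2 | step 3 | methyl 2-{(2R)-2-[(tert-butyldimethylsilyl)oxy]-3-chloropropyl}-2,4-dimethyl-3-oxopentanoate (C2 epimers) | COC(=O)C(C)(C[C@@H](O[Si](C)(C)C(C)(C)C)CCl)C(=O)C(C)C
F3 | step 3 | methyl (5S)-5-[(tert-butyldimethylsilyl)oxy]-1,3,3-trimethyl-2-oxocyclohexane-1-carboxylate (C1 epimers) | COC(=O)C1(C)C[C@@H](O[Si](C)(C)C(C)(C)C)CC(C)(C)C1=O
F4 | step 10 | (1S,4R)-3,5,5-trimethyl-4-[(E)-2-(2-methyl-1,3-dioxolan-2-yl)ethenyl]cyclohex-2-en-1-ol | O[C@@H]1C=C(C)[C@H](/C=C/C2(C)OCCO2)C(C)(C)C1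
F5 | step 10 | (1R,4R)-3,5,5-trimethyl-4-[(E)-2-(2-methyl-1,3-dioxolan-2-yl)ethenyl]cyclohex-2-en-1-yl 4-nitrobenzoate | O=C(O[C@H]1C=C(C)[C@H](/C=C/C2(C)OCCO2)C(C)(C)C1)c1ccc(cc1)[N+](=O)[O-]
F6 | step 14 | (2E,4E)-5-[(1R,4R)-4-hydroxy-2,6,6-trimethylcyclohex-2-en-1-yl]-3-methylpenta-2,4-dienenitrile | O[C@H]1C=C(C)[C@H](/C=C/C(C)=C/C#N)C(C)(C)C1
F7 | step 14 | (2E,4E)-5-[(1R,4R)-4-hydroxy-2,6,6-trimethylcyclohex-2-en-1-yl]-3-methylpenta-2,4-dienal | O[C@H]1C=C(C)[C@H](/C=C/C(C)=C/C=O)C(C)(C)C1
F8 | step 14 | (1R,4R)-3,5,5-trimethyl-4-[(1E,3E)-3-methyl-5-oxopenta-1,3-dien-1-yl]cyclohex-2-en-1-yl hexadecanoate | CCCCCCCCCCCCCCCC(=O)O[C@H]1C=C(C)[C@H](/C=C/C(C)=C/C=O)C(C)(C)C1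
F9 | step 14 | (3R)-3-(tetradecanoyloxy)-12'-apo-β-caroten-12'-ol | OC/C(C)=C/C=C/C=C(C)/C=C/C=C(C)/C=C/C1=C(C)C[C@@H](OC(=O)CCCCCCCCCCCCC)CC1(C)C
F10 | step 14 | [(3R)-3-(tetradecanoyloxy)-12'-apo-β-caroten-12'-yl]triphenylphosphonium bromide | [Br-].c1ccccc1[P+](c1ccccc1)(c1ccccc1)C/C(C)=C/C=C/C=C(C)/C=C/C=C(C)/C=C/C1=C(C)C[C@@H](OC(=O)CCCCCCCCCCCCC)CC1(C)C
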